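I counted turnovers.

in all of them: substrate 0.20 M; enzyme 20 µM

| run | remark |
|---|---|
| winter | the very flask that is asked about, followed so far |
| flask |  |

winter run (percent of the substrate charged)

| time / min | target / % |
|---|---|
| 0.417 | 0.9 |
| 0.667 | 2.2 |
| 1.33 | 3.8 |
| 2.00 | 6.0 |
| 3.00 | 5.7 |
| 5.00 | 11.4 |

(each reading ± 1 percentage point)

- the analysis behind the earlier runs scatters by 1 percentage point, standard deviation
- no earlier run changes the charge of enzyme; that part of a forecast is a guess

- factor on the rate of making target when 30 % of the substrate are converted if enzyme is charged twice over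
- factor on the rate when 30 % of the substrate are converted if enzyme is charged at 2.0 µM instead

From the winter reading at 5.00 min, 11.4 % of the substrate as target, I read a turnover frequency, target made per minute per enzyme charged on average up to that time, of 228 min⁻¹. No earlier run changes the enzyme, so my reckoning was a guess: if each enzyme kept its frequency at equal conversion, the rate would follow the charge, giving factors of 2 and 0.100. The forecast gave 2 and 0.1, on the ground that “rate is proportional to enzyme”.

The flasks gave 2.01 and 0.0994.

    substrate + enzyme ⇌ complex (K = 3.10 M⁻¹, k = 6760 M⁻¹ s⁻¹)
    complex ⇌ enzyme + target (K = 2.80 M, k = 11.0 s⁻¹)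
    enzyme → spent catalyst (k = 3.80 × 10⁻⁴ s⁻¹)
    substrate → uncatalysed product (k = 0.00116 s⁻¹)

At 30 % conversion, reached after 3.73 min, the flask charged at 20 µM made target at 0.00371 M min⁻¹, which per enzyme charged is 186 min⁻¹, or 0.814 of the frequency I had read. The flask charged at 2.0 µM gave, at that conversion, 184 min⁻¹ per enzyme charged, or 0.809 of it. Taking the loss of substrate to uncatalysed product out of the flask charged at 20 µM lifted the apparent order in enzyme at that conversion from 1.0 to 1.3.

The runs stem from a simulated flask with constants of no real substance; the scatter is artificial.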